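## Retrosynthetic overview

1. Locants used here: C1 (ring carbon bearing CO2H), C2 (=CH), C3 (CHOH), C4, C5 (CH2), C6, C7 (octyl), C8, C9=C10, C11 (C–OH), C12 (bonded to C4, C11, C13), C13 (bonded to C6, C8, C12). Rings: cyclobutane C6–C7–C8–C13, cyclopentane C4–C5–C6–C13–C12, ring A C8–C9=C10–C11–C12–C13, ring B C1=C2–C3–C4–C12–C11.
2. The cis-3,11-diol flanking the C1=C2 ester alkene is traced back to a 3,11-endoperoxide, i.e. singlet oxygen [4+2] on the ring B diene C11=C1–C2=C3. That diene comes from a Diels–Alder adduct by α,β-dehydrogenation of its ester (sulfenylation, sulfoxide elimination).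
3. Key disconnection C4–C12 (together with C1–C11): intramolecular Diels–Alder reaction of a (2E,4E)-dienoate arm with the C11=C12 alkene of a bicyclo[4.2.0]octa-2,4-diene, closing the cyclopentane and ring B at once. Enabling feature: the cis-fused cyclobutane (C6, C7, C8, C13) carries the C5 arm on its concave face, so C4 lies under C12 of ring A, and ring B with its alkene shifted to C2=C3 is a Diels–Alder cyclohexene tethered through C5–C6–C13.
4. The arm is attached by hydroboration of a methylenecyclobutane and B-alkyl Suzuki–Miyaura coupling (C5–C4 bond) with ethyl (2E,4E)-5-iodopenta-2,4-dienoate. The ring A diene comes from bromination and double dehydrobromination, and the cyclobutanone from an auxiliary-controlled keteniminium [2+2] cycloaddition to cyclohexa-1,4-diene.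
5. Ring order: ring A is bought, the cyclobutane is fused onto it (step 2), the cyclopentane and ring B are closed together (step 8), and the two oxygens come last.

Key step: step 8

Remark: the auxiliary enantiomer that gives the (1S,6S) ring fusion of 8 is fixed in a first screen; the two enantiomers of the amine are equally available. Early intermediates are named as bicyclo[4.2.0]octanes, whose C1, C6, C7, C8 become C8, C13, C6, C7 of the target.

## Route

Step 1
Reactants: 1 decanoyl chloride; 2 trans-2,5-dimethylpyrrolidine (enantiomer giving ketone 8 as drawn)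
Product: 3 1-(trans-2,5-dimethylpyrrolidin-1-yl)decan-1-one
Conditions: Et3N, CH2Cl2, 0 °C → rt
Reagents that add atoms: none
Why: N-acylation of a secondary amine by an acid chloride; no stereocentre is touched.

Step 2
Reactants: 3 amide; 4 trifluoromethanesulfonic anhydride; 5 cyclohexa-1,4-diene
Product: 8 (1S,6S,8S)-8-octylbicyclo[4.2.0]oct-3-en-7-one, via keteniminium triflate 6 (not isolated), via cyclobutaniminium triflate 7 (not isolated)
Conditions: Tf2O, 2,4,6-collidine, 5 (3 equiv), ClCH2CH2Cl, −20 °C → 60 °C; then H2O, 60 °C; then DBU (cat.), CH2Cl2, rt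
Reagents that add atoms: water, O
Why: Keteniminium–alkene [2+2] cycloaddition after amide activation, in which the C2-symmetric pyrrolidine shields one face of the keteniminium so the cis ring fusion (C1, C6) forms in one absolute sense, and the epimerisable C8 is then equilibrated to the exo (convex-face) octyl isomer.

Step 3
Reactants: 8 cyclobutanone
Product: 9 (1S,6S,8S)-7-methylidene-8-octylbicyclo[4.2.0]oct-3-ene
Conditions: Ph3PCH3Br, KOtBu, THF, 0 °C → rt
Reagents that add atoms: methyltriphenylphosphonium bromide, C[P+](c1ccccc1)(c1ccccc1)c1ccccc1.[Br-]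
Why: Wittig methylenation of a strained, electrophilic cyclobutanone; the basic medium can only move C8 toward the exo isomer already present.

Step 4
Reactants: 10 ethyl (E)-4-oxobut-2-enoate
Product: 11 ethyl (2E,4E)-5-iodopenta-2,4-dienoate
Conditions: CrCl2, CHI3, THF, 0 °C
Reagents that add atoms: iodoform, IC(I)I
Why: Takai iodoolefination of the aldehyde, E-selective through the geminal dichromium species, with the enoate left untouched.

Step 5
Reactants: 9 methylenecyclobutane; 12 9-borabicyclo[3.3.1]nonane; 11 iododienoate
Product: 14 ethyl (2E,4E)-6-[(1S,6S,7R,8S)-8-octylbicyclo[4.2.0]oct-3-en-7-yl]hexa-2,4-dienoate, via alkylborane 13 (not isolated)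
Conditions: 9-BBN, THF, 0 °C → rt; then 11, PdCl2(dppf) (cat.), AsPh3, Cs2CO3, DMF/THF/H2O, rt
Reagents that add atoms: none
Why: Chemoselective hydroboration of the 1,1-disubstituted exocyclic alkene (much faster than the ring cis-alkene) followed by B-alkyl Suzuki–Miyaura coupling with retention of the dienyl iodide geometry; hydrogen is delivered to C7 from the convex face of the cis-fused bicycle, so the new arm ends endo and trans to the octyl group.

Step 6
Reactants: 14 trienyl ester
Product: 15 ethyl (2E,4E)-6-(trans-3,4-dibromo-8-exo-octyl-cis-bicyclo[4.2.0]octan-7-endo-yl)hexa-2,4-dienoate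
Conditions: Br2 (1.0 equiv), CH2Cl2, −78 °C
Reagents that add atoms: bromine, BrBr
Why: Electrophilic anti addition of bromine through a bromonium ion to the electron-rich ring alkene (the ester-deactivated dienoate should react far more slowly), giving the trans-diaxial dibromide; its two new centres, in either trans arrangement, are erased in step 7.

Step 7
Reactants: 15 dibromide
Product: 16 ethyl (2E,4E)-6-(8-exo-octyl-cis-bicyclo[4.2.0]octa-2,4-dien-7-endo-yl)hexa-2,4-dienoate
Conditions: DBU (4 equiv), THF, rt → 40 °C
Reagents that add atoms: none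
Why: Twofold anti-periplanar E2 dehydrobromination; in the trans-diaxial dibromide the only anti hydrogens sit on C2 and C5, so the conjugated 2,4-diene results and no cyclobutane stereocentre is touched.

Step 8
Reactants: 16 bicyclooctadiene dienoate
Product: 17 tetracyclic ethyl ester with C2=C3 and C9=C10 double bonds (CO2Et on C1 cis to H-11; H-11 cis to H-12; H-4 trans to H-12)
Conditions: toluene (0.01 M, degassed, trace BHT), 110 °C
Reagents that add atoms: none
Why: Thermal suprafacial [4+2] cycloaddition in which the (2E,4E)-dienoate (C4=C3–C2=C1) is the 4π partner and the C11=C12 alkene of ring A the 2π partner; the closest known reaction type is the intramolecular Diels–Alder closure of 7-(penta-2,4-dienyl)bicyclo[4.2.0]octa-2,4-dienes (endiandric type), which needs no activating group because the cis-fused cyclobutane holds C4 within bonding distance of C12. The cyclopentane (C4, C5, C6, C13, C12) closes through the three-atom tether C5–C6–C13 as the ring fused to the new cyclohexene, and ring B (C1, C2, C3, C4, C12, C11) closes as the [4+2] ring itself. C12 and C11 are set by suprafacial addition to the cis ring alkene on its concave face, the only face the endo arm on C6 can reach, so H-11 and H-12 end cis. C4 follows from the E geometry of C3=C4 together with the exo placement of ring A relative to the diene, which the cyclobutane enforces because a diene tucked under ring A would collide with C6 and C7; this gives the trans C4/C12 fusion, while the E geometry of C1=C2 places the ester cis to H-11 (a centre erased in step 10). The selectivity needed is periselectivity, ring A reacting as dienophile and not as diene toward C3=C4, which is expected from the less strained five-plus-six transition state and from the behaviour of dienyl-substituted members of this compound class. Any 8-endo-octyl/7-exo isomer formed by reversible six-electron ring opening to the cyclooctatriene at this temperature cannot cyclise and drains back through 16, so C6 and C7 keep their configuration and only the productive valence isomer is consumed.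

Step 9
Reactants: 17 Diels–Alder adduct; 18 lithium diisopropylamide
Product: 20 C1-phenylthio derivative of 17 (PhS cis to H-11), via lithium dienolate 19 (not isolated)
Conditions: LiN(iPr)2, THF, −78 °C; then PhSSPh, −78 → 0 °C
Reagents that add atoms: diphenyl disulfide, c1ccccc1SSc1ccccc1
Why: Ester enolate formation at the only acidic C–H (C1, α to the ester and allylic) and α-sulfenylation, with the electrophile expected on the convex face so that sulfur ends cis to H-11.

Step 10
Reactants: 20 sulfide; 21 3-chloroperoxybenzoic acid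
Product: 23 ring B diene ester (C11=C1 and C2=C3; C9=C10 retained), via sulfoxide 22 (not isolated)
Conditions: mCPBA (1.0 equiv), CH2Cl2, −78 °C; then toluene, CaCO3, 70 °C
Reagents that add atoms: none
Why: Chemoselective S-oxidation (faster than alkene epoxidation at −78 °C) followed by thermal syn-elimination of the sulfoxide, for which H-11 is the only β-hydrogen, so the C11=C1 alkene forms; a reversible [2,3] shift to the sulfenate only returns to the sulfoxide.

Step 11
Reactants: 23 diene ester
Product: 25 ethyl ester of the target (cis-3,11-diol), via endoperoxide 24 (not isolated)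
Conditions: O2, tetraphenylporphyrin (cat.), visible light, CH2Cl2, −20 °C; then thiourea, MeOH, rt
Reagents that add atoms: dioxygen, O=O
Why: Singlet oxygen [4+2] cycloaddition to the s-cis ring B diene (the C9=C10–C11=C1 unit is s-trans and cannot react) sets C3 and C11 together, cis by suprafaciality and on the convex face (syn to H-12, anti to C13, C8 and the cyclobutane); thiourea then cleaves only the O–O bond.

Step 12
Reactants: 25 diol ester
Product: 27 target acid CNP0106718.3, via lithium carboxylate 26 (not isolated)
Conditions: LiOH, THF/MeOH/H2O, rt; then 1 M HCl to pH 3, 0 °C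
Reagents that add atoms: lithium hydroxide, [Li+].[OH-]
Why: Saponification of the ethyl ester; no stereocentre is epimerisable and the β-hydroxy acid cannot undergo retro-aldol cleavage because C1 is sp2.

## Compound list

1 | decanoyl chloride | CCCCCCCCCC(=O)Cl | starting material
2 | trans-2,5-dimethylpyrrolidine (single enantiomer; the structures of 2, 3, 6 and 7 do not show its hand) | CC1CCC(C)N1 | starting material
3 | 1-(trans-2,5-dimethylpyrrolidin-1-yl)decan-1-one | CCCCCCCCCC(=O)N1C(C)CCC1C | intermediate
4 | trifluoromethanesulfonic anhydride | O=S(=O)(OS(=O)(=O)C(F)(F)F)C(F)(F)F | starting material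
5 | cyclohexa-1,4-diene | C1=CCC=CC1 | starting material
6 | trans-1-(dec-1-en-1-ylidene)-2,5-dimethylpyrrolidinium triflate (keteniminium salt) | CCCCCCCCC=C=[N+]1C(C)CCC1C.[O-]S(=O)(=O)C(F)(F)F | intermediate (not isolated)
7 | cyclobutaniminium triflate of 8 with the auxiliary (8-exo-octyl form drawn) | CCCCCCCC[C@H]1[C@@H]2CC=CC[C@@H]2C1=[N+]3C(C)CCC3C.[O-]S(=O)(=O)C(F)(F)F | intermediate (not isolated)
8 | (1S,6S,8S)-8-octylbicyclo[4.2.0]oct-3-en-7-one (cis-fused, octyl exo) | CCCCCCCC[C@H]1[C@@H]2CC=CC[C@@H]2C1=O | intermediate
9 | (1S,6S,8S)-7-methylidene-8-octylbicyclo[4.2.0]oct-3-ene | CCCCCCCC[C@H]1[C@@H]2CC=CC[C@@H]2C1=C | intermediate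
10 | ethyl (E)-4-oxobut-2-enoate | CCOC(=O)/C=C/C=O | starting material
11 | ethyl (2E,4E)-5-iodopenta-2,4-dienoate | CCOC(=O)/C=C/C=C/I | intermediate
12 | 9-borabicyclo[3.3.1]nonane (9-BBN, THF solution) | B1C2CCCC1CCC2 | starting material
13 | 9-[(8-exo-octyl-cis-bicyclo[4.2.0]oct-3-en-7-endo-yl)methyl]-9-borabicyclo[3.3.1]nonane | CCCCCCCC[C@H]1[C@@H]2CC=CC[C@@H]2[C@@H]1CB3C4CCCC3CCC4 | intermediate (not isolated)
14 | ethyl (2E,4E)-6-[(1S,6S,7R,8S)-8-octylbicyclo[4.2.0]oct-3-en-7-yl]hexa-2,4-dienoate (octyl exo, arm endo) | CCCCCCCC[C@H]1[C@@H]2CC=CC[C@@H]2[C@@H]1C/C=C/C=C/C(=O)OCC | intermediate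
15 | ethyl (2E,4E)-6-(trans-3,4-dibromo-8-exo-octyl-cis-bicyclo[4.2.0]octan-7-endo-yl)hexa-2,4-dienoate (one of the two trans dibromides drawn; the other behaves alike) | CCCCCCCC[C@H]1[C@@H]2C[C@@H](Br)[C@H](Br)C[C@@H]2[C@@H]1C/C=C/C=C/C(=O)OCC | intermediate
16 | ethyl (2E,4E)-6-(8-exo-octyl-cis-bicyclo[4.2.0]octa-2,4-dien-7-endo-yl)hexa-2,4-dienoate (configuration at C1, C6, C7, C8 as in 14) | CCCCCCCC[C@H]1[C@@H]2C=CC=C[C@@H]2[C@@H]1C/C=C/C=C/C(=O)OCC | intermediate
17 | tetracyclic Diels–Alder adduct, ethyl ester, C2=C3 and C9=C10 (CO2Et cis to H-11; H-11 cis to H-12; H-4 trans to H-12) | CCCCCCCC[C@H]1[C@@H]2C=C[C@@H]3[C@@H](C(=O)OCC)C=C[C@H]4C[C@H]1[C@H]2[C@@H]43 | intermediate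
18 | lithium diisopropylamide | [Li+].CC(C)[N-]C(C)C | starting material
19 | lithium dienolate of 17 (enolate geometry not defined) | CCCCCCCC[C@H]1[C@@H]2C=C[C@@H]3C(=C([O-])OCC)C=C[C@H]4C[C@H]1[C@H]2[C@@H]43.[Li+] | intermediate (not isolated)
20 | C1-phenylthio derivative of 17 (PhS cis to H-11) | CCCCCCCC[C@H]1[C@@H]2C=C[C@@H]3[C@](Sc5ccccc5)(C(=O)OCC)C=C[C@H]4C[C@H]1[C@H]2[C@@H]43 | intermediate
21 | 3-chloroperoxybenzoic acid | OOC(=O)c1cccc(Cl)c1 | starting material
22 | sulfoxide of 20 (either configuration at sulfur) | CCCCCCCC[C@H]1[C@@H]2C=C[C@@H]3[C@](S(=O)c5ccccc5)(C(=O)OCC)C=C[C@H]4C[C@H]1[C@H]2[C@@H]43 | intermediate (not isolated)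
23 | ring B diene ester (C11=C1, C2=C3, C9=C10) | CCCCCCCC[C@H]1[C@@H]2C=CC3=C(C(=O)OCC)C=C[C@H]4C[C@H]1[C@H]2[C@@H]43 | intermediate
24 | 3,11-endoperoxide of 23 (peroxide bridge syn to H-12) | CCCCCCCC[C@H]1[C@@H]2C=C[C@]3(OO5)C(C(=O)OCC)=C[C@@H]5[C@H]4C[C@H]1[C@H]2[C@@H]43 | intermediate (not isolated)
25 | ethyl ester of the target (cis-3,11-diol) | CCCCCCCC[C@H]1[C@@H]2C=C[C@]3(O)C(C(=O)OCC)=C[C@@H](O)[C@H]4C[C@H]1[C@H]2[C@@H]43 | intermediate
26 | lithium carboxylate of the target | CCCCCCCC[C@H]1[C@@H]2C=C[C@]3(O)C(C(=O)[O-])=C[C@@H](O)[C@H]4C[C@H]1[C@H]2[C@@H]43.[Li+] | intermediate (not isolated)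
27 | CNP0106718.3 | CCCCCCCC[C@H]1[C@@H]2C=C[C@]3(O)C(C(=O)O)=C[C@@H](O)[C@H]4C[C@H]1[C@H]2[C@@H]43 | target

## Step count and risks

Total step count: 12. Longest linear sequence: 11 (steps 1–3 and 5–12); step 4 makes the coupling partner.

Steps most likely to fail:

Step 2. The strongly electrophilic keteniminium ion may abstract hydride from the doubly allylic CH2 groups of 5 instead of cycloadding, or the auxiliary may discriminate the two faces poorly. The fallback sets out from 1 and 5 and returns at 8. The ketene generated from 1 with Et3N is combined with 5 under EtAlCl2 promotion (CH2Cl2, −78 °C) in a racemic ketene–alkene [2+2] cycloaddition and equilibrated with DBU to racemic 8-exo-octylbicyclo[4.2.0]oct-3-en-7-one F1. LiBH(s-Bu)3 adds hydride from the convex face to give the racemic 7-endo alcohol F2. Lipase-catalysed acetylation (vinyl acetate, lipase from Burkholderia cepacia) resolves it, and the enantiomer with the configuration of 8 is collected, as unreacted alcohol or from the acetate after K2CO3/MeOH, as the single-enantiomer 7-endo alcohol F3. Dess–Martin oxidation then gives 8.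

Step 5. Hydroboration may occur partly on the concave face because the exo octyl group flanks the convex one, and the β-branched alkylborane may transmetallate slowly or lose hydride in the coupling. The fallback sets out from 8 and returns at 14. Horner–Wadsworth–Emmons olefination of 8 (triethyl phosphonoacetate, NaH, THF) gives ethyl (8-exo-octyl-cis-bicyclo[4.2.0]oct-3-en-7-ylidene)acetate F4. Conjugate reduction with [(Ph3P)CuH]6 delivers a small hydride directly to the ring carbon from the convex face and gives the 7-endo acetic ester F5. iBu2AlH at −78 °C gives the aldehyde F6, and a vinylogous Horner–Wadsworth–Emmons reaction with triethyl 4-phosphonocrotonate and LiN(SiMe3)2 gives 14 without any cross-coupling.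

Step 11. Singlet oxygen may approach the concave face, be taken up slowly by the ester-deactivated diene, or react in the ene mode at C9=C10. The fallback sets out from 20 and returns at 25. Sulfide 20 is oxidised to 22 as in step 10, but the cold solution is treated with P(OMe)3 in MeOH, so the [2,3]-sigmatropic (Mislow–Evans) shift of the allylic sulfoxide is trapped and oxygen is delivered to C3 on the face that carried sulfur, giving the 3-hydroxy C1=C2 ester with H-11 intact F7. SeO2 (cat.) with tBuOOH then hydroxylates the doubly allylic C11–H by an ene/[2,3] sequence on the face of the departing hydrogen to give 25.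

Further compounds
F1 | step 2 | racemic 8-exo-octyl-cis-bicyclo[4.2.0]oct-3-en-7-one (both enantiomers) | CCCCCCCC[C@H]1[C@@H]2CC=CC[C@@H]2C1=O.CCCCCCCC[C@@H]1[C@H]2CC=CC[C@H]2C1=O
F2 | step 2 | racemic 8-exo-octyl-cis-bicyclo[4.2.0]oct-3-en-7-endo-ol (both enantiomers) | CCCCCCCC[C@H]1[C@@H]2CC=CC[C@@H]2[C@@H]1O.CCCCCCCC[C@@H]1[C@H]2CC=CC[C@H]2[C@H]1O
F3 | step 2 | 8-exo-octyl-cis-bicyclo[4.2.0]oct-3-en-7-endo-ol, single enantiomer with the ring configuration of 8 | CCCCCCCC[C@H]1[C@@H]2CC=CC[C@@H]2[C@@H]1O
F4 | step 5 | ethyl (8-exo-octyl-cis-bicyclo[4.2.0]oct-3-en-7-ylidene)acetate (isomer with the ester turned away from C8 drawn; either serves) | CCCCCCCC[C@H]1[C@@H]2CC=CC[C@@H]2/C1=C\C(=O)OCC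
F5 | step 5 | ethyl (8-exo-octyl-cis-bicyclo[4.2.0]oct-3-en-7-endo-yl)acetate | CCCCCCCC[C@H]1[C@@H]2CC=CC[C@@H]2[C@@H]1CC(=O)OCC
F6 | step 5 | (8-exo-octyl-cis-bicyclo[4.2.0]oct-3-en-7-endo-yl)acetaldehyde | CCCCCCCC[C@H]1[C@@H]2CC=CC[C@@H]2[C@@H]1CC=O
F7 | step 11 | ethyl ester of the 11-deoxy target (3-hydroxy, C1=C2, H-11 cis to H-12) | CCCCCCCC[C@H]1[C@@H]2C=C[C@@H]3C(C(=O)OCC)=C[C@@H](O)[C@H]4C[C@H]1[C@H]2[C@@H]43
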